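(The data were computed on assumed constants; noise was put on by code.)

Reagent is the account to keep. Two amounts count in these flasks, the reagent charged and the starting material charged. For green the reagent budget, reagent charged over starting material charged, is 1.20, and for ochre it is 1.44.

| setting | ash | elm | green | ochre |
|---|---|---|---|---|
| starting material | 0.25 M (fed, over 40 min) | 0.25 M (fed, over 40 min) | 0.25 M (fed, over 40 min) | 0.25 M (fed, over 40 min) |
| reagent | 0.20 M | 0.32 M | 0.300 M | 0.360 M |
| remark | run made earlier; the fed solution adds 1.0 times the starting volume | run made earlier; the fed solution adds 1.0 times the starting volume | the fed solution adds 1.0 times the starting volume | the fed solution adds 1.0 times the starting volume |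
| time |  |  | 30 h | 30 h |

| run | time / h | bis adduct / % | single product / % | tetra adduct / % | starting material / % | side product / % |
|---|---|---|---|---|---|---|
| ash | 8.00 | 12 | 29 | 0 | 52 | 2 |
| ash | 15.0 | 24 | 27 | 0 | 44 | 10 |
| ash | 25.0 | 26 | 26 | 0 | 38 | 11 |
| ash | 30.0 | 24 | 26 | 0 | 38 | 11 |
| elm | 4.00 | 14 | 33 | 1 | 54 | 6 |
| elm | 10.0 | 37 | 31 | 0 | 32 | 5 |
| elm | 20.0 | 42 | 29 | 0 | 20 | 4 |
| elm | 30.0 | 48 | 27 | 0 | 18 | 12 |

(each reading ± 2 percentage points)

- which of these there is most of at the end, counted by the starting material in it, green (single product / side product / starting material / bis adduct)
- which of these there is most of at the end, counted by the starting material in it, ochre (single product / side product / starting material / bis adduct)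
- amount of the one of these that there is most of at the end, in percent of the starting material charged, green
- amount of the one of these that there is most of at the end, in percent of the starting material charged, ochre

A single product holds one reagent and a bis adduct two, while each fraction counted as side product holds 0.5. At 30.0 h the ash readings add up to a use of 0.795 against a budget of 0.800, and the elm readings to 1.29 against 1.28. Each reading carries a scatter of 2 percentage points, so these uses read as level with their budgets. Supposing that green and ochre also use their budgets by that time, the budget can be turned into an amount of bis adduct. A first round takes elm's 27% of single product from green's budget and gives 46.5% bis adduct. But side product takes reagent too, so a second round puts ash's 11% back in, which gives 43.7% for green and 55.8% for ochre.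

The forecast names bis adduct for green at 43%, range 38% to 47%, and bis adduct for ochre at 54%, range 48% to 59%, with the words “The reagent balance explains the runs.” The reckoning here stands higher than the forecast for green and for ochre.

    reagent + tetra adduct → over-reaction product (k = 1.30 M⁻¹ h⁻¹)
    reagent + bis adduct → triple product (k = 0.0260 M⁻¹ h⁻¹)
    reagent + triple product → tetra adduct (k = 0.0330 M⁻¹ h⁻¹)
    starting material + single product → side product (k = 0.130 M⁻¹ h⁻¹)
    reagent + single product → bis adduct (k = 1.70 M⁻¹ h⁻¹)
    starting material + reagent → single product (k = 1.40 M⁻¹ h⁻¹)
    starting material + tetra adduct ⇌ idle adduct, settled at all times (K = 6.80 M⁻¹)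

Green ends at 42.4% bis adduct and ochre at 54.9%, with bis adduct ahead in both. Green keeps 2.6% of its reagent, so it has used 1.17 of its budget of 1.20. The same flask with 1.0 M of starting material has a budget of 0.300 and keeps 0% of its reagent. In that flask bis adduct stands at 4.21%, and starting material stands highest at 59.1%.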